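The runs were generated by integration on assumed constants, noise included.

The slowness of the late fall of X in the delta run carries the question at 15 d.

in all of them: Q 24 mM
- eta: L 24 mM; the very flask that is asked about, followed so far
- delta: L 16 mM; run made earlier
- flask: L 24.0 mM; time 15 d

| run | time / d | X / % | E / % | Q / % |
|---|---|---|---|---|
| eta | 0.417 | 51.8 | 6.3 | 40.1 |
| eta | 1.04 | 66.5 | 20.6 | 10.1 |
| eta | 2.08 | 56.6 | 41.7 | 0.7 |
| eta | 3.00 | 46.0 | 53.2 | 0 |
| delta | 1.67 | 62.9 | 34.4 | 3.6 |
| delta | 3.00 | 46.7 | 52.8 | 0.5 |
| delta | 5.00 | 32.7 | 66.5 | 0 |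
| delta | 6.00 | 29.4 | 68.9 | 0 |

(scatter of a reading: 0.5 percentage points)

- ratio of X to E at 15 min
- ratio of X to E at 8.0 h
- ratio of X to E at 15 d
- which of X and E there is more of at 15 d

Two extreme versions bracket the end of delta. If X passed to E one way, X would lose the same factor each day, so the fall from 3.00 d to 5.00 d puts X at 27.4% by 6.00 d. Delta read 29.4%, higher than that. If X and E already stood still by 6.00 d, the ratio would be 0.427, but X still dropped 3.3 percentage points in the last day, more than the scatter. So the end lies between: a two-way step under thermodynamic control.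

With Q at 0.5% by 3.00 d, take the excess of X over its end level to shrink by a fixed factor f per day. The two-day drop is 14 points.

two-day drop / last drop = (1 + f) / (f × f), so f = 0.617

end X = X at 6.00 d − last drop × f / (1 − f) = 24.1%

end E = X and E together − end X, so end X / end E = 0.324

This is the end ratio, X over E once the two stop shifting, a reading with the scatter of its readings. At 3.00 d eta read X 46.0% and delta 46.7%, 0.7 points apart despite different L, so the ratio is carried to the flask. Shrinking by f per day, the excess of delta comes to 0.069 points at 15 d, less than the scatter.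

The forecast gives 35, 10.5 and 0.32, with E ahead, its end ratio “reached well before 15 d”. This reckoning gives 0.324 for the end ratio and nothing for the early times.

The flask gives 4.68 at 15 min, 10.1 at 8.0 h and 0.346 at 15 d, with E ahead.

    2 L → G (k = 0.0360 /M/min)
    Q ⇌ L (K = 0.0490, k = 0.00270 /min)
    X ⇌ E (K = 2.90, k = 2.60 × 10⁻⁴ /min)
    Q → X (k = 0.00150 /min)
    L → E (k = 5.90 × 10⁻⁴ /min)

The forecast stands higher than the flask at 15 min, and the end agrees: after a thousand times the latest time the ratio is 0.345. With G at 1.10%, the end ratio puts X at 24.2% in the flask, which ends at 25.4%. The neighbour with 41 mM of L holds G at 2.08%, so the end ratio puts its X at 24.0%. That neighbour ends with X at 25.2% and a ratio of 0.346.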